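In a one-step world I would ask one thing of a flask: how long to wait. Here the starting material gives an intermediate with two exits, partner or a second intermediate, so the wait and the yield part company.

    2 intermediate → homo product (k1 = 0.00536 M⁻¹ s⁻¹, Ea1 = 75.0 kJ mol⁻¹)
    starting material → intermediate (k2 = 0.00564 s⁻¹, Ea2 = 81.0 kJ mol⁻¹)
    partner + intermediate → target (k3 = 0.0342 M⁻¹ s⁻¹, Ea3 = 69.0 kJ mol⁻¹)
    gas ⇌ partner, rate k4*(csat - [partner]) (k4 = 0.00398 s⁻¹, csat = 200 mM)
    (constants at 25 °C)

| setting | Sunday's | Thursday's | Friday's | Saturday's |
|---|---|---|---|---|
| starting material | 0.80 M | 0.80 M | 0.80 M | 0.80 M |
| gas | 200 mM (held) | 200 mM (held) | 200 mM (held) | 200 mM (held) |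
| temperature | 25 °C | −25 °C | 0 °C |  |
| time | 1.0 h | 1.0 h | 1.0 h | 1.0 h |
| remark |  |  |  | at −25 °C until 20 min, from then on at 25 °C |

- percent here means starting material units held: one homo product counts as two
- a step written with two of one species runs at k times the square of its concentration and takes two of it each time
- at the start none of partner is dissolved
- the constants hold at 25 °C; other temperatures follow from the activation energies

- the flask with the highest amount of target, in percent of the starting material charged ("all alike" if they lie within 1.5 percentage points) (Sunday's / Thursday's / Friday's / Saturday's / all alike)
- final target, as a percentage of the starting material charged, in Sunday's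
- final target, as a percentage of the starting material charged, in Thursday's
- final target, as a percentage of the starting material charged, in Friday's
- final target, as a percentage of the starting material charged, in Saturday's

Take partner at its saturation concentration, 200 mM, so that capture is pseudo-first-order, and let the intermediate stand where dimerisation by itself removes what the full charge delivers. Capture over dimerisation there is 0.983 at 25 °C; I call this ratio N, the capture number. It is the capture constant times 200 mM, divided by the square root of the product of 2, the dimerisation constant, the formation constant and the charge.

N near one is a coin toss: the first share of target, N over one plus N, is 49.6%. But capture lowers the intermediate and so weakens dimerisation, which makes the ratio r of capture to dimerisation equal to N times the root of one plus r. Putting the first answer back gives r = 1.39, and once more 1.52, a share of 60.3%.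

Is one number enough? No. At −25 °C, in Thursday's, N rises to 2.04, yet I reckon that 2.81% of the charge turns over in 1.0 h. In Sunday's the starting material has a half-life of 2.05 min, shorter than the 2.90 min half-time of the filling of partner, reckoned with nothing using it, so I put that flask below the share. Saturday's cold 20 min fill partner to 99.2% of saturation while 0.936% of the charge reacts, though that store is a quarter of the charge. I commit to Saturday's first, at about 60.3%.

The forecast also names Saturday's, at 61%, a little above my share, with 49.5% in Sunday's, 0.1% in Thursday's and 34% in Friday's, on the ground that “simulated partner catches the intermediate burst after warming”.

The flasks give Saturday's first at 61.6%, then 49.4% in Sunday's, 33.6% in Friday's and 0.121% in Thursday's. Dimerisation is the main reason for the target missing in Sunday's: with that step taken away, Sunday's ends at >99.9% instead of 49.4%. N weighs capture against that step, and at 2.0 M of starting material, a neighbour of Saturday's, N at 25 °C falls to 0.622. Two rounds then give a share of 45.4% for the full charge with partner saturated, and that neighbour ends lower, at 33.8% target and 66.2% homo product.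

(The numbers of this flask were set for the occasion; what happens was integrated by code.)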